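## Retrosynthetic overview

1. The (S)-para-quinol methyl ether is disconnected at the C4–OMe bond: enantioselective oxidative methoxylation (dearomatization) of the 2-allyl-4-alkenyl-5-methoxyphenol with a chiral diacetoxyiodoarene and MeOH.
2. The 2-allylphenol comes from an aromatic Claisen rearrangement of the allyl aryl ether, itself made by O-allylation of the stilbenoid phenol.
3. The stilbenoid phenol comes from a Heck coupling of 4-bromo-3-methoxyphenol with (E)-methyl isoeugenol, which sets the (E)-trisubstituted alkene.
4. The chiral oxidant comes from perborate oxidation of the C2-symmetric bis(lactamide) iodoarene.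
5. Ring order: both six-membered rings are bought as benzene rings and no ring is built; the phenol ring becomes the cyclohexa-2,5-dienone only in the last step.

Assumption: methyl isoeugenol is used as the ≥98 % (E) grade and the (R,R)-bis(mesityl-lactamide) iodoarene is bought (otherwise three known steps from 2-iodoresorcinol and (S)-lactate). The sense of induction in the new step is a proposal that must be assigned by experiment; if the (R,R)-reagent gives the (R)-product, the (S,S)-antipode from (R)-lactate is used in the same way.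

## Route

Step 1
Reactants: 1 4-bromo-3-methoxyphenol; 2 (E)-methyl isoeugenol (1,2-dimethoxy-4-[(E)-prop-1-enyl]benzene)
Product: 3 4-[(E)-1-(3,4-dimethoxyphenyl)prop-1-en-2-yl]-3-methoxyphenol
Conditions: 2 (1.5 equiv), Pd(OAc)2 (5 mol %), [HP(t-Bu)3]BF4 (10 mol %), Cy2NMe (2.5 equiv), 1,4-dioxane, 100 °C, 16 h
Reagents that add atoms: none
Why: Mizoroki–Heck arylation in which the electron-rich aryl bromide adds to the bulky zerovalent palladium–P(t-Bu)3 species, syn carbopalladation places the aryl group on the methyl-bearing carbon (palladium benzylic), and the only possible syn β-hydride elimination gives the (E)-alkene with the two aryl groups trans; no stereocentre is formed.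

Step 2
Reactants: 3 4-[(E)-1-(3,4-dimethoxyphenyl)prop-1-en-2-yl]-3-methoxyphenol; 4 allyl bromide
Product: 5 4-[(E)-2-(4-allyloxy-2-methoxyphenyl)prop-1-enyl]-1,2-dimethoxybenzene
Conditions: allyl bromide (1.3 equiv), K2CO3 (2 equiv), acetone, reflux, 6 h
Reagents that add atoms: allyl bromide (4), C=CCBr
Why: Williamson ether synthesis on the only acidic OH, with nothing else in the molecule reactive toward K2CO3 or a primary allylic bromide.

Step 3
Reactants: 5 4-[(E)-2-(4-allyloxy-2-methoxyphenyl)prop-1-enyl]-1,2-dimethoxybenzene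
Product: 7 2-allyl-4-[(E)-1-(3,4-dimethoxyphenyl)prop-1-en-2-yl]-5-methoxyphenol, via 6-allylcyclohexa-2,4-dienone tautomer 6 (not isolated)
Conditions: PhNEt2, 190 °C (sealed tube or microwave), 2–4 h
Reagents that add atoms: none
Why: Aromatic Claisen rearrangement ([3,3]-sigmatropic shift to dienone 6, then enolization) in which the allyl group goes to the ortho carbon para to OMe, because the methoxy group, buttressed by the bulky neighbouring alkenyl group, turns its methyl toward the other ortho carbon and shields it; the transient sp3 centre of 6 is lost on enolization.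

Step 4
Reactants: 8 (R,R)-2-iodo-1,3-bis[1-(mesitylcarbamoyl)ethoxy]benzene; 9 acetic acid
Product: 10 (R,R)-2-(diacetoxyiodo)-1,3-bis[1-(mesitylcarbamoyl)ethoxy]benzene
Conditions: NaBO3·4H2O (10 equiv), AcOH, 45 °C, 6 h; evaporate, CH2Cl2/H2O, triturate with hexane
Reagents that add atoms: acetic acid (9), CC(=O)O
Why: Perborate/acetic acid oxidation of an aryl iodide (peracetic acid formed in situ) to the trivalent-iodine diacetate, a standard ArI(OAc)2 preparation that leaves the two lactamide stereocentres untouched.

Step 5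
Reactants: 7 2-allyl-4-[(E)-1-(3,4-dimethoxyphenyl)prop-1-en-2-yl]-5-methoxyphenol; 10 (R,R)-2-(diacetoxyiodo)-1,3-bis[1-(mesitylcarbamoyl)ethoxy]benzene; 11 methanol
Product: 13 (4S)-2-allyl-4-[(E)-1-(3,4-dimethoxyphenyl)prop-1-en-2-yl]-4,5-dimethoxycyclohexa-2,5-dien-1-one, via aryloxy(acetoxy)iodane 12 (not isolated)
Conditions: 10 (1.1 equiv), MeOH (10 equiv), 4 Å MS, CH2Cl2, −60 to −40 °C, 6 h; sat. aq NaHCO3; chromatography on Et3N-deactivated silica (8 recovered and re-oxidized)
Reagents that add atoms: methanol (11), CO
Why: Proposed new method: phenol 7 exchanges for one acetate on trivalent iodine to give 12, in which the two lactamide N–H···O hydrogen bonds fold the mesityl amide arms into a C2-symmetric helical pocket; the 2-allyl group forces the aryloxy ligand to sit with its unsubstituted C6 edge inward and one ring face stacked on a mesityl amide, so methanol, hydrogen-bonded to the remaining acetate ligand, adds to the open Si face of C4 (the face from which C5, the alkenyl carbon and C3 run anticlockwise) in a concerted SN2′-type displacement in which iodine leaves as the monovalent aryl iodide 8, forming the C4–OMe bond and the (S)-centre, while low temperature and non-polar CH2Cl2 suppress the free phenoxenium (racemic) path and the twist of the 1-methylvinyl group out of the ring plane disfavours attack at the remote benzylic carbon; the closest known reaction types are racemic PhI(OAc)2/MeOH para-quinol ether formation and chiral aryl-iodide-mediated enantioselective spirolactonizing or hydroxylative phenol dearomatization, whereas an enantioselective intermolecular para-methoxylation creating a tertiary ether centre on a 4-alkenylphenol has not been shown.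

## Compound list

1 | 4-bromo-3-methoxyphenol | COc1cc(O)ccc1Br | starting material
2 | (E)-methyl isoeugenol, 1,2-dimethoxy-4-[(E)-prop-1-enyl]benzene | C/C=C/c1ccc(OC)c(OC)c1 | starting material
3 | 4-[(E)-1-(3,4-dimethoxyphenyl)prop-1-en-2-yl]-3-methoxyphenol | COc1cc(O)ccc1/C(C)=C/c1ccc(OC)c(OC)c1 | intermediate
4 | allyl bromide | C=CCBr | starting material
5 | 4-[(E)-2-(4-allyloxy-2-methoxyphenyl)prop-1-enyl]-1,2-dimethoxybenzene | C=CCOc1ccc(/C(C)=C/c2ccc(OC)c(OC)c2)c(OC)c1 | intermediate
6 | 6-allyl-4-[(E)-1-(3,4-dimethoxyphenyl)prop-1-en-2-yl]-3-methoxycyclohexa-2,4-dien-1-one (racemic at C6, not isolated) | C=CCC1C=C(/C(C)=C/c2ccc(OC)c(OC)c2)C(OC)=CC1=O | intermediate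
7 | 2-allyl-4-[(E)-1-(3,4-dimethoxyphenyl)prop-1-en-2-yl]-5-methoxyphenol | C=CCc1cc(/C(C)=C/c2ccc(OC)c(OC)c2)c(OC)cc1O | intermediate
8 | (R,R)-2-iodo-1,3-bis[1-(mesitylcarbamoyl)ethoxy]benzene | Cc1cc(C)c(NC(=O)[C@@H](C)Oc2cccc(O[C@H](C)C(=O)Nc3c(C)cc(C)cc3C)c2I)c(C)c1 | starting material
9 | acetic acid | CC(=O)O | starting material
10 | (R,R)-2-(diacetoxyiodo)-1,3-bis[1-(mesitylcarbamoyl)ethoxy]benzene | Cc1cc(C)c(NC(=O)[C@@H](C)Oc2cccc(O[C@H](C)C(=O)Nc3c(C)cc(C)cc3C)c2I(OC(C)=O)OC(C)=O)c(C)c1 | intermediate
11 | methanol | CO | starting material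
12 | acetoxy{2,6-bis[(R)-1-(mesitylcarbamoyl)ethoxy]phenyl}(aryloxy)iodane, aryloxy = phenoxide of 7 (not isolated) | Cc1cc(C)c(NC(=O)[C@@H](C)Oc2cccc(O[C@H](C)C(=O)Nc3c(C)cc(C)cc3C)c2I(OC(C)=O)Oc2cc(OC)c(/C(C)=C/c3ccc(OC)c(OC)c3)cc2CC=C)c(C)c1 | intermediate
13 | (4S)-2-allyl-4-[(E)-1-(3,4-dimethoxyphenyl)prop-1-en-2-yl]-4,5-dimethoxycyclohexa-2,5-dien-1-one | C=CCC1=C[C@](OC)(/C(C)=C/c2ccc(OC)c(OC)c2)C(OC)=CC1=O | target

## Step count and risk

Total steps: 5. Longest linear sequence: 4 (1 → 3 → 5 → 7 → 13); step 4 is a one-step side branch that prepares oxidant 10.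

Steps most likely to fail:

Step 5 (the proposed new enantioselective para-methoxylation). The risks are low or inverted enantioselectivity if the free phenoxenium path competes, and attack of methanol at the benzylic carbon or at an ortho position. Fallback with known chemistry: setting out from 7, oxidation with PhI(OAc)2 in MeOH at 0 °C (or constant-current anodic oxidation in MeOH/LiClO4) gives the racemic quinol ether, rac-2-allyl-4-[(E)-1-(3,4-dimethoxyphenyl)prop-1-en-2-yl]-4,5-dimethoxycyclohexa-2,5-dien-1-one F5. Preparative chiral SFC on an amylose tris(3,5-dimethylphenylcarbamate) phase then separates the enantiomers, and the (S)-enantiomer is 13, where the fallback comes back to the route. This replaces asymmetric induction by resolution, at the cost of at most half the material.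

Step 3 (Claisen regioselectivity between the two ortho carbons). Fallback: setting out from 3 and skipping 5, iodination with the iodine–morpholine complex (I2, morpholine, CH2Cl2/MeOH, 0 °C) takes place ortho to OH at the unhindered carbon para to OMe, giving 4-[(E)-1-(3,4-dimethoxyphenyl)prop-1-en-2-yl]-2-iodo-5-methoxyphenol F4. Stille coupling of F4 with allyltributylstannane (Pd(PPh3)4, LiCl, DMF, 80 °C) then gives 7, where the fallback comes back to the route. Here the position is fixed by intermolecular electrophilic substitution and cross-coupling instead of a sigmatropic shift.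

Step 1 (Heck regiochemistry and reactivity of an electron-rich bromophenol toward a 1,2-disubstituted alkene). Fallback: setting out from 2, bromine addition (Br2, CH2Cl2, −20 °C) gives 4-(1,2-dibromopropyl)-1,2-dimethoxybenzene F1. Double dehydrobromination (KOt-Bu, THF, 0 °C to rt) gives 1,2-dimethoxy-4-(prop-1-yn-1-yl)benzene F2. Copper-catalysed syn hydroboration (CuCl/Xantphos, NaOt-Bu, B2pin2, MeOH, THF, rt; boron on the methyl-bearing carbon) gives 2-[(Z)-1-(3,4-dimethoxyphenyl)prop-1-en-2-yl]-4,4,5,5-tetramethyl-1,3,2-dioxaborolane F3. Suzuki–Miyaura coupling of F3 with 1 (Pd(dppf)Cl2, K3PO4, dioxane/H2O, 80 °C) proceeds with retention and gives 3, where the fallback comes back to the route.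

Further compounds

F1 | step 1 | 4-(1,2-dibromopropyl)-1,2-dimethoxybenzene (diastereomer mixture) | COc1ccc(C(Br)C(C)Br)cc1OC
F2 | step 1 | 1,2-dimethoxy-4-(prop-1-yn-1-yl)benzene | CC#Cc1ccc(OC)c(OC)c1
F3 | step 1 | 2-[(Z)-1-(3,4-dimethoxyphenyl)prop-1-en-2-yl]-4,4,5,5-tetramethyl-1,3,2-dioxaborolane | CC1(C)OB(/C(C)=C/c2ccc(OC)c(OC)c2)OC1(C)C
F4 | step 3 | 4-[(E)-1-(3,4-dimethoxyphenyl)prop-1-en-2-yl]-2-iodo-5-methoxyphenol | COc1cc(O)c(I)cc1/C(C)=C/c1ccc(OC)c(OC)c1
F5 | step 5 | rac-2-allyl-4-[(E)-1-(3,4-dimethoxyphenyl)prop-1-en-2-yl]-4,5-dimethoxycyclohexa-2,5-dien-1-one | C=CCC1=CC(OC)(/C(C)=C/c2ccc(OC)c(OC)c2)C(OC)=CC1=O
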